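**Retrosynthetic overview**

- The route rests on the chain C(=O)–CH(OH)–CH2 that joins C6 of the chromene (ring A) to C1 of the 4-hydroxyphenyl ring (ring B). It has three carbons, an aryl group on each end carbon and the only stereocentre, an oxygen-bearing CH, in the middle, which is the atom pattern of epichlorohydrin.
- Target ⇐ bis-silylated α-silyloxy ketone ⇐ (oxidation of the ring A benzylic CH2) silyl ether of an (S)-1,3-diarylpropan-2-ol.
- (S)-1,3-Diarylpropan-2-ol ⇐ (both aryl–CH2 bonds) 4-silyloxyphenyl Grignard reagent + (S)-epichlorohydrin + chromen-6-yl Grignard reagent, joined in one flask.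
- Ring order: ring B is bought; the pyran ring is closed onto ring A first (step 1); the only other ring closure is the transient oxirane inside the key step.

Key step: step 5

Remark on the chemistry: ring A is taken from commercial 4-bromo-3-methoxyphenol instead of a resorcinol, so the chromene annulation meets a single free phenol and the methyl ether is in place from the start. Both Grignard reagents are prepared and used as titrated THF solutions.

**Route**

Step 1
Reactants: 1 4-bromo-3-methoxyphenol; 2 3-methylbut-2-enal
Product: 5 6-bromo-7-methoxy-2,2-dimethyl-2H-chromene, via benzodioxaborinine 3 (not isolated), via ortho-quinone methide 4 (not isolated)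
Conditions: PhB(OH)2 (1 equiv), AcOH, toluene, reflux, Dean–Stark trap
Reagents that add atoms: none
Why: Phenylboronic acid-mediated ortho-specific condensation of a phenol with an enal (boronate-templated ortho-alkylation to 3, thermal cycloreversion to 4 with release of the boronic acid, oxa-6π electrocyclisation), which should engage C6 of 1, the unhindered ortho position para to the methoxy group, and not C2 between the two oxygen substituents.

Step 2
Reactants: 5 6-bromo-7-methoxy-2,2-dimethyl-2H-chromene
Product: 6 (7-methoxy-2,2-dimethyl-2H-chromen-6-yl)magnesium bromide (THF solution)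
Conditions: Mg turnings, I2 (cat.), THF, 50 °C
Reagents that add atoms: magnesium, [Mg]
Why: Grignard formation by insertion of magnesium into the aryl C–Br bond, to which the aryl methyl ether, the chromene alkene and the gem-dimethyl pyran are inert.

Step 3
Reactants: 7 4-bromophenol
Product: 8 (4-bromophenoxy)(tert-butyl)dimethylsilane
Conditions: TBSCl, imidazole, DMF, rt
Reagents that add atoms: tert-butyldimethylsilyl chloride, CC(C)(C)[Si](C)(C)Cl
Why: Imidazole-promoted silylation of a phenol, giving a silyl ether that tolerates Grignard formation and organocopper chemistry.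

Step 4
Reactants: 8 (4-bromophenoxy)(tert-butyl)dimethylsilane
Product: 9 4-(tert-butyldimethylsilyloxy)phenylmagnesium bromide (THF solution)
Conditions: Mg turnings, I2 (cat.), THF, 40 °C
Reagents that add atoms: magnesium, [Mg]
Why: Grignard formation from an aryl bromide; aryl tert-butyldimethylsilyl ethers are stable to magnesium and to arylmagnesium halides in THF.

Step 5
Reactants: 9 4-(tert-butyldimethylsilyloxy)phenylmagnesium bromide; 10 (S)-epichlorohydrin; 6 (7-methoxy-2,2-dimethyl-2H-chromen-6-yl)magnesium bromide
Product: 13 (S)-1-[4-(tert-butyldimethylsilyloxy)phenyl]-3-(7-methoxy-2,2-dimethyl-2H-chromen-6-yl)propan-2-ol, via chlorohydrin magnesium alkoxide 11 (not isolated), via benzyloxirane 12 (not isolated)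
Conditions: 10 (1.05 equiv), Li2CuCl4 (3 mol %), THF, −40 °C, 9 (1.0 equiv) added dropwise, −40 to −20 °C; KOtBu (1.0 equiv), −20 to 0 °C; Li2CuCl4 (5 mol %), 6 (1.3 equiv), −30 to 0 °C; aq. NH4Cl
Reagents that add atoms: none
Why: The arylcopper species formed from 9 and the copper salt (reduced in the flask to monovalent copper) attacks the unsubstituted oxirane CH2 of 10 by SN2 displacement to give alkoxide 11; KOtBu exchanges the counter-ion, the alkoxide displaces chloride to form oxirane 12, and the arylcopper species from 6 opens 12 at its CH2 terminus. The closest known reaction type is the sequential copper-catalysed addition of two different Grignard reagents to enantiopure epichlorohydrin, here telescoped in one flask. The only ring closed is the transient oxirane, by 3-exo-tet displacement; no ring of the product is formed. No new stereocentre arises, because the C–O bond at the carbinol carbon is never broken, so the configuration of 10 is carried unchanged into 13, and adding ring B first and ring A second to the S enantiomer places the two aryl groups as the target requires. The step needs attack at the terminal carbon in both openings and attack on the oxirane in preference to direct displacement of chloride, which would lead to the mirror-image oxirane; the unhindered CH2 termini and low-temperature copper catalysis should secure both, and a slight deficit of 9 keeps the symmetrical bis(ring B) carbinol down.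

Step 6
Reactants: 13 (S)-1-[4-(tert-butyldimethylsilyloxy)phenyl]-3-(7-methoxy-2,2-dimethyl-2H-chromen-6-yl)propan-2-ol
Product: 14 tert-butyl{4-[(S)-2-(tert-butyldimethylsilyloxy)-3-(7-methoxy-2,2-dimethyl-2H-chromen-6-yl)propyl]phenoxy}dimethylsilane
Conditions: TBSCl, imidazole, DMAP (cat.), DMF, 40 °C
Reagents that add atoms: tert-butyldimethylsilyl chloride, CC(C)(C)[Si](C)(C)Cl
Why: Silylation of a secondary alcohol, which masks the carbinol so that it can neither be oxidised nor capture the benzylic cation in the next step.

Step 7
Reactants: 14 tert-butyl{4-[(S)-2-(tert-butyldimethylsilyloxy)-3-(7-methoxy-2,2-dimethyl-2H-chromen-6-yl)propyl]phenoxy}dimethylsilane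
Product: 16 (S)-2-(tert-butyldimethylsilyloxy)-3-[4-(tert-butyldimethylsilyloxy)phenyl]-1-(7-methoxy-2,2-dimethyl-2H-chromen-6-yl)propan-1-one, via benzylic alcohol 15 (not isolated)
Conditions: DDQ (2.5 equiv), 1,4-dioxane/H2O (10:1), rt
Reagents that add atoms: water, O
Why: DDQ benzylic oxidation, in which hydride abstraction from the ring A CH2 (ortho to the methoxy group and para to the pyran oxygen) gives a doubly oxygen-stabilised cation that water traps to alcohol 15 and a second equivalent of DDQ takes to the aryl ketone; the ring B CH2 has only one silyloxy donor and should react far more slowly, the chromene has no hydrogen at C2 to lose, the new acyl group deactivates the product, and the stereocentre is not touched.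

Step 8
Reactants: 16 (S)-2-(tert-butyldimethylsilyloxy)-3-[4-(tert-butyldimethylsilyloxy)phenyl]-1-(7-methoxy-2,2-dimethyl-2H-chromen-6-yl)propan-1-one
Product: 17 Lespeflorin C7, (S)-2-hydroxy-3-(4-hydroxyphenyl)-1-(7-methoxy-2,2-dimethyl-2H-chromen-6-yl)propan-1-one
Conditions: HF·pyridine, pyridine, THF, 0 °C to rt
Reagents that add atoms: none
Why: Fluoride-mediated desilylation of the secondary alkyl and the aryl silyl ether under buffered, weakly acidic conditions, which avoids the enolisation of the α-hydroxy ketone that a basic fluoride source could cause, so the S configuration should be retained.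

**Compound list**

1 | 4-bromo-3-methoxyphenol | COc1cc(O)ccc1Br | starting material
2 | 3-methylbut-2-enal | CC(C)=CC=O | starting material
3 | 6-bromo-7-methoxy-4-(2-methylprop-1-en-1-yl)-2-phenyl-4H-1,3,2-benzodioxaborinine | COc1cc2OB(c3ccccc3)OC(C=C(C)C)c2cc1Br | intermediate (not isolated)
4 | 4-bromo-3-methoxy-6-(3-methylbut-2-en-1-ylidene)cyclohexa-2,4-dien-1-one | COC1=CC(=O)C(=CC=C(C)C)C=C1Br | intermediate (not isolated)
5 | 6-bromo-7-methoxy-2,2-dimethyl-2H-chromene | COc1cc2c(cc1Br)C=CC(C)(C)O2 | intermediate
6 | (7-methoxy-2,2-dimethyl-2H-chromen-6-yl)magnesium bromide | COc1cc2c(cc1[Mg]Br)C=CC(C)(C)O2 | intermediate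
7 | 4-bromophenol | Oc1ccc(Br)cc1 | starting material
8 | (4-bromophenoxy)(tert-butyl)dimethylsilane | CC(C)(C)[Si](C)(C)Oc1ccc(Br)cc1 | intermediate
9 | 4-(tert-butyldimethylsilyloxy)phenylmagnesium bromide | Br[Mg]c1ccc(O[Si](C)(C)C(C)(C)C)cc1 | intermediate
10 | (S)-epichlorohydrin | ClC[C@@H]1CO1 | starting material
11 | bromomagnesium (S)-1-chloro-3-[4-(tert-butyldimethylsilyloxy)phenyl]propan-2-olate | ClC[C@@H](O[Mg]Br)Cc1ccc(O[Si](C)(C)C(C)(C)C)cc1 | intermediate (not isolated)
12 | (S)-2-[4-(tert-butyldimethylsilyloxy)benzyl]oxirane | C1O[C@H]1Cc1ccc(O[Si](C)(C)C(C)(C)C)cc1 | intermediate (not isolated)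
13 | (S)-1-[4-(tert-butyldimethylsilyloxy)phenyl]-3-(7-methoxy-2,2-dimethyl-2H-chromen-6-yl)propan-2-ol | COc1cc2c(cc1C[C@@H](O)Cc1ccc(O[Si](C)(C)C(C)(C)C)cc1)C=CC(C)(C)O2 | intermediate
14 | tert-butyl{4-[(S)-2-(tert-butyldimethylsilyloxy)-3-(7-methoxy-2,2-dimethyl-2H-chromen-6-yl)propyl]phenoxy}dimethylsilane | COc1cc2c(cc1C[C@@H](O[Si](C)(C)C(C)(C)C)Cc1ccc(O[Si](C)(C)C(C)(C)C)cc1)C=CC(C)(C)O2 | intermediate
15 | (2S)-2-(tert-butyldimethylsilyloxy)-3-[4-(tert-butyldimethylsilyloxy)phenyl]-1-(7-methoxy-2,2-dimethyl-2H-chromen-6-yl)propan-1-ol, both C1 epimers | COc1cc2c(cc1C(O)[C@@H](O[Si](C)(C)C(C)(C)C)Cc1ccc(O[Si](C)(C)C(C)(C)C)cc1)C=CC(C)(C)O2 | intermediate (not isolated)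
16 | (S)-2-(tert-butyldimethylsilyloxy)-3-[4-(tert-butyldimethylsilyloxy)phenyl]-1-(7-methoxy-2,2-dimethyl-2H-chromen-6-yl)propan-1-one | COc1cc2c(cc1C(=O)[C@@H](O[Si](C)(C)C(C)(C)C)Cc1ccc(O[Si](C)(C)C(C)(C)C)cc1)C=CC(C)(C)O2 | intermediate
17 | Lespeflorin C7, (S)-2-hydroxy-3-(4-hydroxyphenyl)-1-(7-methoxy-2,2-dimethyl-2H-chromen-6-yl)propan-1-one | COc1cc2c(cc1C(=O)[C@@H](O)Cc1ccc(O)cc1)C=CC(C)(C)O2 | target

**Step count**

Total: 8 steps. Longest linear sequence: 6 steps (1 → 2 → 5 → 6 → 7 → 8, or equally 3 → 4 → 5 → 6 → 7 → 8).

**Steps most likely to fail, with fallbacks**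

Step 7. Hydride abstraction may not discriminate cleanly between the two benzylic methylenes. The ring A benzylic cation may also take a 1,2-hydride shift from the silyloxy-bearing carbon before water traps it, which would erase the stereocentre, or the electron-rich chromene may be attacked oxidatively. The fallback introduces the carbonyl by acylation instead of oxidation and sets out from Grignard reagent 6. Commercial methyl (S)-2-hydroxy-3-(4-hydroxyphenyl)propanoate F1 is bis-silylated (TBSCl, imidazole, DMF, rt) to methyl (S)-2-(tert-butyldimethylsilyloxy)-3-[4-(tert-butyldimethylsilyloxy)phenyl]propanoate F2. Treatment with MeNHOMe·HCl and iPrMgCl (THF, −20 °C) should convert F2 into the Weinreb amide (S)-2-(tert-butyldimethylsilyloxy)-3-[4-(tert-butyldimethylsilyloxy)phenyl]-N-methoxy-N-methylpropanamide F3. Addition of 6 to F3 (THF, −20 to 0 °C) should stop at the chelated tetrahedral adduct and release ketone 16 on work-up, where the route is rejoined; the stereocentre then comes from the lactate and is not touched.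

Step 5. In the single flask, closure of the chlorohydrin alkoxide may be incomplete in the presence of magnesium salts, and tert-butoxide may attack the aryl silyl ether. Residual first Grignard reagent may cross over into symmetrical carbinols, and halide opening and reclosure of epichlorohydrin may erode the enantiomeric purity. The fallback separates the two bond formations and changes the second one; it sets out from 9, 10 and bromide 5. The first copper-catalysed opening (Li2CuCl4, THF, −40 °C) is quenched with aq. NH4Cl and (S)-1-chloro-3-[4-(tert-butyldimethylsilyloxy)phenyl]propan-2-ol F4 is isolated and purified. NaH in THF at 0 °C should close it to oxirane 12, now isolated so that its enantiomeric purity can be checked. Bromide 5 is converted by bromine–lithium exchange (n-BuLi, THF, −78 °C) into (7-methoxy-2,2-dimethyl-2H-chromen-6-yl)lithium F5, which should open 12 at the terminal carbon in the presence of BF3·OEt2 at −78 °C to give 13, where the route is rejoined.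

Step 1. The boronate-templated condensation may stall on the bromine-deactivated phenol, the enal may oligomerise under the acidic reflux, or some annulation may occur at C2 between the two oxygen substituents. The fallback builds the pyran ring by a propargyl Claisen sequence and sets out from 1. O-Alkylation with 3-chloro-3-methylbut-1-yne (K2CO3, KI, acetone, reflux) should give 1-bromo-2-methoxy-4-[(2-methylbut-3-yn-2-yl)oxy]benzene F6. Heating F6 in N,N-diethylaniline at about 190 °C should bring about aromatic Claisen rearrangement, 1,5-hydrogen shift and oxa-6π electrocyclisation, mainly toward the position para to the methoxy group, to give 5, where the route is rejoined.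

**Further compounds**

F1 | step 7 | methyl (S)-2-hydroxy-3-(4-hydroxyphenyl)propanoate | COC(=O)[C@@H](O)Cc1ccc(O)cc1
F2 | step 7 | methyl (S)-2-(tert-butyldimethylsilyloxy)-3-[4-(tert-butyldimethylsilyloxy)phenyl]propanoate | COC(=O)[C@@H](O[Si](C)(C)C(C)(C)C)Cc1ccc(O[Si](C)(C)C(C)(C)C)cc1
F3 | step 7 | (S)-2-(tert-butyldimethylsilyloxy)-3-[4-(tert-butyldimethylsilyloxy)phenyl]-N-methoxy-N-methylpropanamide | CON(C)C(=O)[C@@H](O[Si](C)(C)C(C)(C)C)Cc1ccc(O[Si](C)(C)C(C)(C)C)cc1
F4 | step 5 | (S)-1-chloro-3-[4-(tert-butyldimethylsilyloxy)phenyl]propan-2-ol | ClC[C@@H](O)Cc1ccc(O[Si](C)(C)C(C)(C)C)cc1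
F5 | step 5 | (7-methoxy-2,2-dimethyl-2H-chromen-6-yl)lithium | COc1cc2c(cc1[Li])C=CC(C)(C)O2
F6 | step 1 | 1-bromo-2-methoxy-4-[(2-methylbut-3-yn-2-yl)oxy]benzene | COc1cc(OC(C)(C)C#C)ccc1Br
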